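The depsidone is cut at the diaryl ether C–O bond and at the bond between ring A and its CH2OH carbon. Ring A (the methyl-bearing ring) holds, on three adjacent carbons, the ether oxygen, the hydroxymethyl carbon and the phenolic oxygen, which is the substitution triad a 3-carbamoyloxy aryne can deliver. In one operation a ring B phenoxide attacks the aryne carbon meta to the carbamate oxygen and the resulting aryl anion pulls the carbamoyl group over from oxygen to carbon: ether bond, C–C bond and free ring A phenol. The precursors are a ring A ortho-silylaryl triflate carrying the diethylcarbamate and an allyl ester, and a hexasubstituted ring B phenol (allyl ether, acetonide, methyl ester, dimethyl acetal).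

Key step: step 12

Remarks on the chemistry, before the route:
- Ring B is the ring fused to the hydroxyphthalide. Locants in the names refer to the parent benzoate (ester carbon = C1).
- Assumption: the lactol carbon of the 3-hydroxyphthalide is the only stereocentre and it epimerises through the open formyl acid. Its (S) configuration (CIP order ring O > OH > aryl C > H) is therefore set in the last two steps, and the target must be kept as a solid or in neutral, dry, aprotic solution.
- Design choices: ring A starts from orsellinic acid so that the allyl ester is present from the first step, and silicon is placed by a retro-Brook shift, not by a directed lithiation, which the acidic toluate methyl group would not tolerate. In ring B the aldehyde is carried as its acetal from the moment it is made, because a free formyl group next to the methyl ester makes that ester very labile to aqueous base; this lability is used only in step 17.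

Step 1
Reactants: 1 orsellinic acid; 2 allyl bromide
Product: 3 allyl orsellinate
Conditions: allyl bromide, KHCO3, DMF, 25 °C
Reagents that add atoms: allyl bromide (2), C=CCBr
Why: Carboxylate O-alkylation (SN2): KHCO3 ionises only the carboxylic acid, so both phenols stay free and the allyl ester needed for the late palladium release is in place from the start.

Step 2
Reactants: 3 allyl orsellinate
Product: 4 allyl 2,4-dihydroxy-3-iodo-6-methylbenzoate
Conditions: I2, NaHCO3, THF/H2O, 0 °C
Reagents that add atoms: iodine, II
Why: Electrophilic aromatic iodination of a resorcinol-type phenoxide: under bicarbonate I2 is expected to enter the carbon between the two oxygens, as with resorcinol itself, the other open carbon being shielded by the methyl group.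

Step 3
Reactants: 4 allyl 2,4-dihydroxy-3-iodo-6-methylbenzoate; 5 diethylcarbamoyl chloride
Product: 6 allyl 4-(diethylcarbamoyloxy)-2-hydroxy-3-iodo-6-methylbenzoate
Conditions: Et2NCOCl, K2CO3, MeCN, 60 °C
Reagents that add atoms: diethylcarbamoyl chloride (5), CCN(CC)C(=O)Cl
Why: Selective O-carbamoylation (acyl substitution): the C4 hydroxyl is the more acidic and is not hydrogen-bonded, whereas the C2 hydroxyl is chelated to the ester and flanked by iodine.

Step 4
Reactants: 6 allyl 4-(diethylcarbamoyloxy)-2-hydroxy-3-iodo-6-methylbenzoate
Product: 9 ring A silyl triflate (allyl 4-(diethylcarbamoyloxy)-6-methyl-2-(trifluoromethylsulfonyloxy)-3-(trimethylsilyl)benzoate), via trimethylsilyl ether 7 (not isolated), via lithium silylphenoxide 8 (not isolated)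
Conditions: HMDS, THF, 65 °C, then evaporation; n-BuLi, THF, −100 °C; Tf2O, −100 → 0 °C
Reagents that add atoms: hexamethyldisilazane, C[Si](C)(C)N[Si](C)(C)C; trifluoromethanesulfonic anhydride, O=S(=O)(OS(=O)(=O)C(F)(F)F)C(F)(F)F
Why: Retro-Brook sequence: iodine–lithium exchange at −100 °C should outrun attack on the di-ortho-substituted ester, the aryllithium takes the silyl group from the neighbouring oxygen (1,3-O→C shift, faster than a carbamoyl shift at this temperature) and the lithium phenoxide is triflated in the same flask.

Step 5
Reactants: 10 methyl orsellinate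
Product: 12 methyl 2,4,5-trihydroxy-6-methylbenzoate, via aryl potassium sulfate 11 (not isolated)
Conditions: K2S2O8, NaOH, H2O, 5 → 20 °C; then HCl, Na2SO3, 70 °C
Reagents that add atoms: K2S2O8, [K+].[K+].[O-]S(=O)(=O)OOS(=O)(=O)[O-]
Why: Elbs persulfate oxidation: peroxodisulfate attacks the phenoxide para to the C2 oxygen, the only open para position, and acid hydrolysis of the aryl sulfate releases the new C5 phenol.

Step 6
Reactants: 12 methyl 2,4,5-trihydroxy-6-methylbenzoate
Product: 13 methyl 2,4,5-triacetoxy-6-methylbenzoate
Conditions: Ac2O, pyridine, DMAP (cat.), 25 °C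
Reagents that add atoms: acetic anhydride, CC(=O)OC(C)=O
Why: Peracetylation (acyl transfer) protects the air-sensitive triol and deactivates the ring so that the next bromination goes to the methyl group.

Step 7
Reactants: 13 methyl 2,4,5-triacetoxy-6-methylbenzoate
Product: 14 methyl 2,4,5-triacetoxy-6-(dibromomethyl)benzoate
Conditions: NBS (2.4 equiv), AIBN, PhCF3, 90 °C, visible light
Reagents that add atoms: N-bromosuccinimide, O=C1CCC(=O)N1Br
Why: Wohl–Ziegler radical bromination: with the ring deactivated by three acetoxy groups and the ester, hydrogen abstraction occurs twice at the only benzylic position and gives the benzal bromide, which is at the aldehyde oxidation level.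

Step 8
Reactants: 14 methyl 2,4,5-triacetoxy-6-(dibromomethyl)benzoate
Product: 15 methyl 2-(dimethoxymethyl)-3,4,6-trihydroxybenzoate
Conditions: NaOMe, MeOH, 0 → 25 °C, argon; AcOH to pH 7
Reagents that add atoms: sodium methoxide NaOMe, [Na+].[O-]C; methanol, CO
Why: Zemplén-type transesterification removes the acetates, and the ortho-phenoxide then drives two bromide-for-methoxide exchanges (solvolysis of a benzal halide to its acetal), so the aldehyde appears only in masked form while methanolysis of the methyl ester is degenerate.

Step 9
Reactants: 15 methyl 2-(dimethoxymethyl)-3,4,6-trihydroxybenzoate; 2 allyl bromide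
Product: 16 methyl 4-(allyloxy)-2-(dimethoxymethyl)-3,6-dihydroxybenzoate
Conditions: allyl bromide (1.05 equiv), KHCO3, DMF, 40 °C, argon
Reagents that add atoms: allyl bromide (2), C=CCBr
Why: Williamson etherification: bicarbonate ionises only the C4 hydroxyl (para to the ester, most acidic, least hindered), while the C6 hydroxyl is chelated to the ester and the C3 hydroxyl is flanked by the acetal.

Step 10
Reactants: 16 methyl 4-(allyloxy)-2-(dimethoxymethyl)-3,6-dihydroxybenzoate
Product: 17 methyl 4-(allyloxy)-2-(dimethoxymethyl)-3,6-dihydroxy-5-(hydroxymethyl)benzoate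
Conditions: aq. HCHO, KOH, H2O/THF, 0 → 25 °C, argon; AcOH to pH 7
Reagents that add atoms: formaldehyde, C=O
Why: Lederer–Manasse hydroxymethylation: the phenoxide attacks formaldehyde through the only unsubstituted ring carbon, which lies between two oxygens, and acetal, allyl ether and the hindered ester are stable to cold aqueous base.

Step 11
Reactants: 17 methyl 4-(allyloxy)-2-(dimethoxymethyl)-3,6-dihydroxy-5-(hydroxymethyl)benzoate
Product: 18 ring B phenol (methyl 5-(allyloxy)-7-(dimethoxymethyl)-6-hydroxy-2,2-dimethyl-4H-1,3-benzodioxine-8-carboxylate)
Conditions: 2,2-dimethoxypropane, PPTS (cat.), acetone, 25 °C; Et3N quench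
Reagents that add atoms: 2,2-dimethoxypropane, COC(C)(C)OC
Why: Acid-catalysed transketalisation: only the ester-side hydroxyl has the CH2OH group as neighbour, so a single six-membered 1,3-benzodioxine forms, and the dry, methanol-releasing medium leaves the dimethyl acetal intact.

Step 12
Reactants: 18 ring B phenol; 9 ring A silyl triflate
Product: 22 diaryl ether (allyl 3-(diethylcarbamoyl)-4-hydroxy-6-methyl-2-aryloxybenzoate), via potassium phenoxide 19 (not isolated), via ring A aryne 20 (not isolated), via aryl anion adduct 21 (not isolated)
Conditions: KH, 18-crown-6, THF, 0 °C; then CsF and slow addition of 9, THF, 25 °C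
Reagents that add atoms: none
Why: Proposed new method: fluoride removes the trimethylsilyl group of 9 and triflate departs to give aryne 20, the pre-formed, crown-activated phenoxide 19 adds to the aryne carbon meta to the carbamate oxygen (diaryl ether C–O bond), and aryl anion 21, which lies ortho to the carbamate, attacks the carbamoyl carbon through a four-membered transition state and expels the ring A phenoxide (new C–C bond); the closest known reactions are the O-arylation of phenols by arynes from ortho-silylaryl triflates, the anionic ortho-Fries shift of aryl carbamates and the addition/thia-Fries sequence of 3-triflyloxyarynes. No ring is closed and no stereocentre is formed. The step needs site selectivity in the addition: the inductively withdrawing carbamate oxygen distorts the aryne and stabilises charge on the adjacent carbon, which should outweigh the weaker pull of the twisted allyl ester on the other flank. It also needs the acyl shift to outrun protonation, which is why the phenol is fully deprotonated with KH (H2 leaves) and the medium is THF without acidic O–H or C–H bonds. Loss of triflate from the silicate should be faster than a premature acyl shift, as in the related 2-silyl-1,3-bis(triflyloxy)arenes.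

Step 13
Reactants: 22 diaryl ether
Product: 23 seco acid
Conditions: Pd(PPh3)4 (cat.), pyrrolidine, THF, 25 °C
Reagents that add atoms: none
Why: Tsuji–Trost deallylation: zerovalent palladium ionises both the allyl ester and the allyl aryl ether to π-allyl complexes that pyrrolidine captures, and the neutral amine medium leaves acetal, acetonide, amide and methyl ester untouched.

Step 14
Reactants: 23 seco acid
Product: 24 depsidone amide
Conditions: DCC, CH2Cl2 (high dilution), 25 °C
Reagents that add atoms: none
Why: Carbodiimide lactonisation: the O-acylisourea of the ring A acid is captured by the ring B hydroxyl held next to it by the ether bridge (seven-membered depsidone ring), while the ring A phenol is meta to the acid and hydrogen-bonded to the amide.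

Step 15
Reactants: 24 depsidone amide
Product: 25 depsidone aldehyde
Conditions: Cp2Zr(H)Cl (3 equiv), THF, 25 °C; then H2O
Reagents that add atoms: none
Why: Reduction of a tertiary amide with Cp2Zr(H)Cl: hydride adds to the amide carbonyl to give a zirconated hemiaminal that releases the aldehyde on hydrolysis, a reaction known to spare esters and to work on hindered N,N-diethylbenzamides.

Step 16
Reactants: 25 depsidone aldehyde
Product: 26 depsidone alcohol
Conditions: NaBH4, THF/EtOH, −20 °C; aq. NH4Cl
Reagents that add atoms: none
Why: Borohydride reduction: the aldehyde is reduced much faster than the hindered aryl lactone or the methyl ester at low temperature, and the new alcohol, meta to the lactone carbonyl, cannot attack it.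

Step 17
Reactants: 26 depsidone alcohol
Product: 28 racemic lactol, via formyl methyl ester 27 (not isolated)
Conditions: 1 M HCl, THF, 25 °C; then aq. NaHCO3 to pH 8, 25 °C; then HCl to pH 2, 0 °C
Reagents that add atoms: water, O
Why: Acetal and ketal hydrolysis followed by neighbouring-group ester hydrolysis: at pH 8 the hydrate anion of the freed formyl group attacks the adjacent twisted methyl ester intramolecularly (a strongly accelerated, known pathway of ortho-formylbenzoates), so the ester is lost under conditions that should leave the hindered depsidone lactone alone, and acidification closes the hydroxyphthalide as the racemate.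

Step 18
Reactants: 28 racemic lactol
Product: 29 (S)-triacetate
Conditions: lipase (Burkholderia cepacia lipase or Candida antarctica lipase B, selected for the (S)-acetate), vinyl acetate, Et3N (cat.), THF, 30 °C
Reagents that add atoms: vinyl acetate, C=COC(C)=O
Why: Lipase-catalysed dynamic kinetic resolution by acylation: the hemiacetal epimerises through its open form under the weakly basic conditions while the enzyme acetylates one enantiomer, so the enzyme sets the lactol stereocentre as a configurationally stable acylal (a subtilisin-type protease is the usual source of the opposite preference if the lipases give the (R)-acetate), and both primary alcohols are acetylated as well.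

Step 19
Reactants: 29 (S)-triacetate
Product: 30 target CNP0155661.1
Conditions: enzyme of step 18, n-BuOH, THF/MTBE, 25 °C; crystallisation
Reagents that add atoms: none
Why: Lipase-catalysed alcoholysis: acyl–oxygen cleavage removes the three acetates under neutral, water-free conditions without breaking a bond at the stereocentre, and the enzyme's preference for the (S)-acetate should upgrade the enantiomeric purity before crystallisation.

Compound list
1 | orsellinic acid (2,4-dihydroxy-6-methylbenzoic acid) | Cc1cc(O)cc(O)c1C(=O)O | starting material
2 | allyl bromide | C=CCBr | starting material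
3 | allyl orsellinate (allyl 2,4-dihydroxy-6-methylbenzoate) | C=CCOC(=O)c1c(C)cc(O)cc1O | intermediate
4 | allyl 2,4-dihydroxy-3-iodo-6-methylbenzoate | C=CCOC(=O)c1c(C)cc(O)c(I)c1O | intermediate
5 | diethylcarbamoyl chloride | CCN(CC)C(=O)Cl | starting material
6 | allyl 4-(diethylcarbamoyloxy)-2-hydroxy-3-iodo-6-methylbenzoate | C=CCOC(=O)c1c(C)cc(OC(=O)N(CC)CC)c(I)c1O | intermediate
7 | trimethylsilyl ether of 6 at the C2 oxygen (not isolated) | C=CCOC(=O)c1c(C)cc(OC(=O)N(CC)CC)c(I)c1O[Si](C)(C)C | intermediate
8 | lithium 2-(allyloxycarbonyl)-5-(diethylcarbamoyloxy)-3-methyl-6-(trimethylsilyl)phenoxide (not isolated) | C=CCOC(=O)c1c(C)cc(OC(=O)N(CC)CC)c([Si](C)(C)C)c1[O-].[Li+] | intermediate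
9 | ring A silyl triflate: allyl 4-(diethylcarbamoyloxy)-6-methyl-2-(trifluoromethylsulfonyloxy)-3-(trimethylsilyl)benzoate | C=CCOC(=O)c1c(C)cc(OC(=O)N(CC)CC)c([Si](C)(C)C)c1OS(=O)(=O)C(F)(F)F | intermediate
10 | methyl orsellinate (methyl 2,4-dihydroxy-6-methylbenzoate) | COC(=O)c1c(C)cc(O)cc1O | starting material
11 | potassium 4,6-dihydroxy-3-(methoxycarbonyl)-2-methylphenyl sulfate (not isolated) | COC(=O)c1c(C)c(OS(=O)(=O)[O-])c(O)cc1O.[K+] | intermediate
12 | methyl 2,4,5-trihydroxy-6-methylbenzoate | COC(=O)c1c(C)c(O)c(O)cc1O | intermediate
13 | methyl 2,4,5-triacetoxy-6-methylbenzoate | COC(=O)c1c(C)c(OC(C)=O)c(OC(C)=O)cc1OC(C)=O | intermediate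
14 | methyl 2,4,5-triacetoxy-6-(dibromomethyl)benzoate | COC(=O)c1c(C(Br)Br)c(OC(C)=O)c(OC(C)=O)cc1OC(C)=O | intermediate
15 | methyl 2-(dimethoxymethyl)-3,4,6-trihydroxybenzoate | COC(=O)c1c(C(OC)OC)c(O)c(O)cc1O | intermediate
16 | methyl 4-(allyloxy)-2-(dimethoxymethyl)-3,6-dihydroxybenzoate | COC(=O)c1c(C(OC)OC)c(O)c(OCC=C)cc1O | intermediate
17 | methyl 4-(allyloxy)-2-(dimethoxymethyl)-3,6-dihydroxy-5-(hydroxymethyl)benzoate | COC(=O)c1c(C(OC)OC)c(O)c(OCC=C)c(CO)c1O | intermediate
18 | ring B phenol: methyl 5-(allyloxy)-7-(dimethoxymethyl)-6-hydroxy-2,2-dimethyl-4H-1,3-benzodioxine-8-carboxylate | Oc1c(OCC=C)c2COC(C)(C)Oc2c(C(=O)OC)c1C(OC)OC | intermediate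
19 | potassium phenoxide of 18 (not isolated) | [K+].[O-]c1c(OCC=C)c2COC(C)(C)Oc2c(C(=O)OC)c1C(OC)OC | intermediate
20 | ring A aryne: allyl 4-(diethylcarbamoyloxy)-6-methyl-2,3-didehydrobenzoate (not isolated) | C=CCOC(=O)C1=C(C)C=C(OC(=O)N(CC)CC)C#C1 | intermediate
21 | aryl anion adduct: diaryl ether with the carbanion on the ring A carbon between the ether oxygen and the carbamate, potassium salt (not isolated) | C=CCOC(=O)c1c(C)cc(OC(=O)N(CC)CC)[c-]c1Oc3c(OCC=C)c4COC(C)(C)Oc4c(C(=O)OC)c3C(OC)OC.[K+] | intermediate
22 | diaryl ether: allyl 3-(diethylcarbamoyl)-4-hydroxy-6-methyl-2-aryloxybenzoate, aryl = ring B of 18 bound through its former phenol oxygen | C=CCOC(=O)c1c(C)cc(O)c(C(=O)N(CC)CC)c1Oc3c(OCC=C)c4COC(C)(C)Oc4c(C(=O)OC)c3C(OC)OC | intermediate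
23 | seco acid: 22 with the allyl ester cleaved to CO2H and the ring B allyl ether cleaved to OH | OC(=O)c1c(C)cc(O)c(C(=O)N(CC)CC)c1Oc3c(O)c4COC(C)(C)Oc4c(C(=O)OC)c3C(OC)OC | intermediate
24 | depsidone amide: seven-membered lactone between the ring A carboxyl and the ring B hydroxyl of 23; ring A keeps CH3, OH and CONEt2; ring B keeps acetonide, CO2CH3 and CH(OCH3)2 | Cc1cc(O)c(C(=O)N(CC)CC)c2c1C(=O)Oc1c3COC(C)(C)Oc3c(C(=O)OC)c(C(OC)OC)c1O2 | intermediate
25 | depsidone aldehyde: 24 with CHO in place of CONEt2 | Cc1cc(O)c(C=O)c2c1C(=O)Oc1c3COC(C)(C)Oc3c(C(=O)OC)c(C(OC)OC)c1O2 | intermediate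
26 | depsidone alcohol: 24 with CH2OH in place of CONEt2 | Cc1cc(O)c(CO)c2c1C(=O)Oc1c3COC(C)(C)Oc3c(C(=O)OC)c(C(OC)OC)c1O2 | intermediate
27 | formyl methyl ester: 26 without the acetonide and with CH(OCH3)2 hydrolysed to CHO (not isolated) | Cc1cc(O)c(CO)c2c1C(=O)Oc1c(CO)c(O)c(C(=O)OC)c(C=O)c1O2 | intermediate
28 | racemic lactol: hydroxyphthalide closed between the ring B carboxyl and formyl carbons, racemic at the lactol carbon | Cc1cc(O)c(CO)c2c1C(=O)Oc1c(CO)c(O)c3c(c1O2)C(O)OC3=O | intermediate
29 | (S)-triacetate: 28 acetylated at the lactol oxygen and at both CH2OH groups, (S) at the acylal carbon | Cc1cc(O)c(COC(C)=O)c2c1C(=O)Oc1c(COC(C)=O)c(O)c3c(c1O2)[C@@H](OC(C)=O)OC3=O | intermediate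
30 | target CNP0155661.1, (S) at the lactol carbon | Cc1cc(O)c(CO)c2c1C(=O)Oc1c(CO)c(O)c3c(c1O2)[C@@H](O)OC3=O | target

Total step count: 19. Longest linear sequence: 15 steps (steps 5–19, from methyl orsellinate 10); the ring A branch is steps 1–4.

Steps most likely to fail

1. Step 12. What may go wrong: the aryl anion is protonated or otherwise consumed before the carbamoyl group shifts, so that the ether bond forms without the C–C bond. Fallback (known chemistry, the two bonds made separately): from 9 and 18 the aryne etherification is run in its ordinary protic form (CsF, MeCN, 25 °C, phenol not deprotonated beforehand), where protonation of the aryl anion is wanted, to give diaryl ether carbamate F1. Pd(PPh3)4/pyrrolidine then frees hydroxy acid F2, DCC at high dilution closes depsidone carbamate F3, and Cp2Zr(H)Cl cleaves the aryl carbamate reductively to depsidone phenol F4. Magnesium-mediated ortho-formylation (MgCl2, Et3N, paraformaldehyde, MeCN, 70 °C) then places the formyl group next to the phenol, the carbon between the two oxygens being expected to react as in the formylation of orsellinates, and the route is rejoined at aldehyde 25.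

2. Step 15. What may go wrong: hydride transfer stalls at the amide, which is flanked on both sides, or spreads to the aryl lactone once excess reagent is used. Fallback (change of order, no lactone present during the reduction): from seco acid 23, Cp2Zr(H)Cl (extra equivalents for the acid and the two phenols) reduces the amide first to give formyl seco acid F5, and DCC lactonisation of this acid at high dilution returns to aldehyde 25.

3. Step 18. What may go wrong: the enzyme does not accept the bulky polycyclic hemiacetal, or epimerisation is too slow to feed a dynamic process, so that conversion or enantioselectivity stays low. Fallback (physical separation instead of catalytic selection): from racemic lactol 28, Ac2O/pyridine gives racemic pentaacetate F6, whose enantiomers are separated by chromatography on a chiral stationary phase to give (S)-pentaacetate F7, a configurationally stable acylal. Lipase-catalysed butanolysis of all five acetates, as in step 19, then gives target 30.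

Further compounds
F1 | step 12 | diaryl ether carbamate: allyl 4-(diethylcarbamoyloxy)-6-methyl-2-aryloxybenzoate, aryl = ring B of 18 | C=CCOC(=O)c1c(C)cc(OC(=O)N(CC)CC)cc1Oc3c(OCC=C)c4COC(C)(C)Oc4c(C(=O)OC)c3C(OC)OC
F2 | step 12 | hydroxy acid: F1 with both allyl groups removed | OC(=O)c1c(C)cc(OC(=O)N(CC)CC)cc1Oc3c(O)c4COC(C)(C)Oc4c(C(=O)OC)c3C(OC)OC
F3 | step 12 | depsidone carbamate: lactone of F2 | Cc1cc(OC(=O)N(CC)CC)cc2c1C(=O)Oc1c3COC(C)(C)Oc3c(C(=O)OC)c(C(OC)OC)c1O2
F4 | step 12 | depsidone phenol: F3 with the carbamate cleaved to OH | Cc1cc(O)cc2c1C(=O)Oc1c3COC(C)(C)Oc3c(C(=O)OC)c(C(OC)OC)c1O2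
F5 | step 15 | formyl seco acid: 23 with CHO in place of CONEt2 | OC(=O)c1c(C)cc(O)c(C=O)c1Oc3c(O)c4COC(C)(C)Oc4c(C(=O)OC)c3C(OC)OC
F6 | step 18 | racemic pentaacetate of 28 | Cc1cc(OC(C)=O)c(COC(C)=O)c2c1C(=O)Oc1c(COC(C)=O)c(OC(C)=O)c3c(c1O2)C(OC(C)=O)OC3=O
F7 | step 18 | (S)-pentaacetate | Cc1cc(OC(C)=O)c(COC(C)=O)c2c1C(=O)Oc1c(COC(C)=O)c(OC(C)=O)c3c(c1O2)[C@@H](OC(C)=O)OC3=O
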